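**Plan**
- Retrosynthesis: the five O-benzyl groups come off last and the C2' ketone is traced back to a C1'≡C2' alkyne. The arene C6–C1' bond is then cut to an aryl bromide and a terminal alkyne, followed by the aryl ester C(=O)–O bond (ring C to unit B), the alkyl ester (unit B to unit A) and the ArCH2–CH(O) bond of unit A.
- Enabling feature: in benzoate ring C the C2' ketone sits two carbons out from C6, ortho to the C1 ester. A C6 alkyne is therefore a masked benzylic ketone, because the C1 ester carbonyl oxygen can reach C2' through a six-membered attack and decide where water adds.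
- Forward order (no ring is formed): ring A arylpropanol, ester with unit B, acylation by the ring C bromo acid, alkyne coupling at C6 bringing the whole five-carbon chain, hydration, global debenzylation.
- Stereochemistry: all three (R) centers are purchased, from (R)-propylene oxide (unit A carbinol, opened at CH2), methyl (R)-3-hydroxybutanoate (unit B) and (R)-pent-4-yn-2-ol (C4'). Later steps act at oxygen or at remote carbons, so no center is inverted or epimerised.

Key step: step 10

Remark: ring C is numbered C1 (carboxyl-bearing), C2 and C4 (oxygenated) and C6 (side chain C1'–C5'); the open-chain β-hydroxy ketone drawn is taken as the target form.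

**Route**

Step 1
Reactants: 1 1,3-bis(benzyloxy)-5-bromobenzene
Product: 3 2,4-bis(benzyloxy)-6-bromobenzaldehyde, via aryl dimethyliminium chloride 2 (not isolated)
Conditions: POCl3, DMF, 0 → 90 °C; then H2O, 0 °C → rt
Reagents that add atoms: N,N-dimethylformamide, CN(C)C=O (formyl carbon); water, O (aldehyde oxygen)
Why: Vilsmeier–Haack formylation, in which the chloroiminium ion should attack the ring carbon flanked by Br and one benzyloxy group and para to the other, the site known to react in 1-bromo-3,5-dialkoxybenzenes, after which water hydrolyses the iminium salt to the aldehyde.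

Step 2
Reactants: 3 2,4-bis(benzyloxy)-6-bromobenzaldehyde
Product: 4 2,4-bis(benzyloxy)-6-bromobenzoic acid
Conditions: NaClO2, NaH2PO4, 2-methyl-2-butene, t-BuOH/THF/H2O, rt
Reagents that add atoms: sodium chlorite, [Na+].[O-]Cl=O
Why: Pinnick oxidation converts the aldehyde to the acid under buffered conditions, the alkene scavenger removing hypochlorous acid so that the electron-rich ring is not chlorinated and the benzyl ethers and the bromide are untouched.

Step 3
Reactants: 1 1,3-bis(benzyloxy)-5-bromobenzene; 5 (R)-propylene oxide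
Product: 7 (R)-1-[3,5-bis(benzyloxy)phenyl]propan-2-ol, via aryl Grignard reagent 6 (not isolated)
Conditions: Mg (I2-activated), THF, reflux; then CuI (10 mol %), 5, −30 → 0 °C; aq NH4Cl
Reagents that add atoms: none
Why: Copper-catalysed Grignard opening of a terminal epoxide, in which the aryl nucleophile attacks the unsubstituted CH2 in an SN2 manner, so the oxygen-bearing stereocenter of 5 takes no part and is carried over unchanged as the (R)-carbinol.

Step 4
Reactants: 8 methyl (R)-3-hydroxybutanoate
Product: 9 methyl (R)-3-[(tert-butyldimethylsilyl)oxy]butanoate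
Conditions: TBSCl, imidazole, DMF, rt
Reagents that add atoms: tert-butyldimethylsilyl chloride, CC(C)(C)[Si](C)(C)Cl
Why: Standard imidazole-promoted O-silylation of a secondary alcohol, which masks the hydroxyl so that the acid made next cannot oligomerise on activation.

Step 5
Reactants: 9 methyl (R)-3-[(tert-butyldimethylsilyl)oxy]butanoate
Product: 10 (R)-3-[(tert-butyldimethylsilyl)oxy]butanoic acid
Conditions: LiOH, THF/MeOH/H2O, 0 °C → rt; then 1 M HCl to pH 3–4, 0 °C
Reagents that add atoms: lithium hydroxide, [Li+].[OH-]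
Why: Saponification of the methyl ester at low temperature, conditions under which a β-silyloxy ester should neither eliminate nor lose the silyl group, the stereocenter not being at an acidic position.

Step 6
Reactants: 7 (R)-1-[3,5-bis(benzyloxy)phenyl]propan-2-ol; 10 (R)-3-[(tert-butyldimethylsilyl)oxy]butanoic acid
Product: 11 (R)-1-[3,5-bis(benzyloxy)phenyl]propan-2-yl (R)-3-[(tert-butyldimethylsilyl)oxy]butanoate
Conditions: DCC, DMAP (cat.), CH2Cl2, 0 °C → rt
Reagents that add atoms: none
Why: Steglich esterification of an unhindered acid with a secondary alcohol, acyl transfer taking place at oxygen so that the carbinol configuration of 7 is retained.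

Step 7
Reactants: 11 (R)-1-[3,5-bis(benzyloxy)phenyl]propan-2-yl (R)-3-[(tert-butyldimethylsilyl)oxy]butanoate
Product: 12 (R)-1-[3,5-bis(benzyloxy)phenyl]propan-2-yl (R)-3-hydroxybutanoate
Conditions: HF·pyridine, pyridine/THF, 0 °C → rt
Reagents that add atoms: none
Why: Fluoride-driven desilylation under buffered, weakly acidic conditions, chosen over basic fluoride sources so that the β-hydroxy ester should neither eliminate nor transacylate.

Step 8
Reactants: 4 2,4-bis(benzyloxy)-6-bromobenzoic acid; 12 (R)-1-[3,5-bis(benzyloxy)phenyl]propan-2-yl (R)-3-hydroxybutanoate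
Product: 14 (R)-4-{[(R)-1-(3,5-bis(benzyloxy)phenyl)propan-2-yl]oxy}-4-oxobutan-2-yl 2,4-bis(benzyloxy)-6-bromobenzoate, via acid chloride 13 (not isolated)
Conditions: (COCl)2, DMF (cat.), CH2Cl2, 0 °C → rt, evaporate; then 12, Et3N, DMAP, CH2Cl2, 0 °C → rt
Reagents that add atoms: none
Why: Acid chloride formation followed by DMAP-catalysed acylation, the N-acylpyridinium ion being reactive enough to overcome the two ortho substituents, and since only the O–H bond of 12 is broken the unit B stereocenter is retained.

Step 9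
Reactants: 15 (R)-pent-4-yn-2-ol
Product: 16 (R)-4-(benzyloxy)pent-1-yne
Conditions: NaH (1.1 equiv), BnBr, Bu4NI (cat.), THF, 0 °C → rt
Reagents that add atoms: benzyl bromide, BrCc1ccccc1
Why: Williamson ether synthesis, in which NaH should deprotonate the alcohol far more readily than the much less acidic alkyne C–H, so benzylation occurs at oxygen and the carbinol center is unaffected.

Step 10
Reactants: 14 (R)-4-{[(R)-1-(3,5-bis(benzyloxy)phenyl)propan-2-yl]oxy}-4-oxobutan-2-yl 2,4-bis(benzyloxy)-6-bromobenzoate; 16 (R)-4-(benzyloxy)pent-1-yne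
Product: 17 (R)-4-{[(R)-1-(3,5-bis(benzyloxy)phenyl)propan-2-yl]oxy}-4-oxobutan-2-yl 2,4-bis(benzyloxy)-6-[(R)-4-(benzyloxy)pent-1-yn-1-yl]benzoate
Conditions: PdCl2(PPh3)2 (5 mol %), CuI (10 mol %), Et3N/THF (degassed), 60–70 °C
Reagents that add atoms: none
Why: Sonogashira coupling: the divalent palladium precatalyst is reduced in the flask to zerovalent palladium, which inserts into the C6–Br bond (activated by the ortho ester carbonyl), the copper acetylide formed from 16, CuI and Et3N transmetalates, and reductive elimination forms the C6–C1' bond. The closest known reaction type is the coupling of 2-bromo-4,6-dialkoxybenzoates with terminal alkynes under the same catalyst pair. No ring is closed and no stereocenter is created; the three existing stereocenters are remote from the reacting carbons, and C4' arrives intact with the alkyne. The step needs chemoselectivity for the aryl C–Br bond and must spare the β-acyloxy ester: the C6 bromide is the only carbon–halogen bond in 14, and triethylamine at moderate temperature should be too weak a base to expel the benzoate from the 3-acyloxybutanoate. Degassing and a slight excess of 16 should keep oxidative alkyne dimerisation from using up the alkyne.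

Step 11
Reactants: 17 (R)-4-{[(R)-1-(3,5-bis(benzyloxy)phenyl)propan-2-yl]oxy}-4-oxobutan-2-yl 2,4-bis(benzyloxy)-6-[(R)-4-(benzyloxy)pent-1-yn-1-yl]benzoate
Product: 18 (R)-4-{[(R)-1-(3,5-bis(benzyloxy)phenyl)propan-2-yl]oxy}-4-oxobutan-2-yl 2,4-bis(benzyloxy)-6-[(R)-4-(benzyloxy)-2-oxopentyl]benzoate
Conditions: AuCl3 (5 mol %), 1,4-dioxane/H2O (10:1), rt
Reagents that add atoms: water, O
Why: Carbonyl-assisted gold-catalysed alkyne hydration, in which trivalent gold activates the C1'≡C2' bond, the C1 ester carbonyl oxygen attacks C2' in a 6-endo-dig manner, water adds to the resulting alkoxybenzopyrylium carbon and the hemi-orthoester opens to the C2' ketone with the ester restored, so the regiochemistry is set by the ortho ester and not by the aryl group.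

Step 12
Reactants: 18 (R)-4-{[(R)-1-(3,5-bis(benzyloxy)phenyl)propan-2-yl]oxy}-4-oxobutan-2-yl 2,4-bis(benzyloxy)-6-[(R)-4-(benzyloxy)-2-oxopentyl]benzoate
Product: 19 hansforester K, (R)-4-{[(R)-1-(3,5-dihydroxyphenyl)propan-2-yl]oxy}-4-oxobutan-2-yl 2,4-dihydroxy-6-[(R)-4-hydroxy-2-oxopentyl]benzoate
Conditions: H2 (1 atm), Pd/C (10 wt% Pd), EtOAc/MeOH, rt
Reagents that add atoms: none
Why: Catalytic hydrogenolysis should cleave the four aryl benzyl ethers and the one alkyl benzyl ether under neutral conditions that leave both esters, the non-conjugated ketone and the β-hydroxy ketone unit untouched, the ester oxygens not being benzylic.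

**Compound list**
1 | 1,3-bis(benzyloxy)-5-bromobenzene | Brc1cc(OCc2ccccc2)cc(OCc2ccccc2)c1 | starting material
2 | N-[2,4-bis(benzyloxy)-6-bromobenzylidene]-N-methylmethanaminium chloride (aryl dimethyliminium chloride) | C[N+](C)=Cc1c(Br)cc(OCc2ccccc2)cc1OCc1ccccc1.[Cl-] | intermediate (not isolated)
3 | 2,4-bis(benzyloxy)-6-bromobenzaldehyde | O=Cc1c(Br)cc(OCc2ccccc2)cc1OCc1ccccc1 | intermediate
4 | 2,4-bis(benzyloxy)-6-bromobenzoic acid | OC(=O)c1c(Br)cc(OCc2ccccc2)cc1OCc1ccccc1 | intermediate
5 | (R)-propylene oxide, (R)-2-methyloxirane | C[C@@H]1CO1 | starting material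
6 | [3,5-bis(benzyloxy)phenyl]magnesium bromide | Br[Mg]c1cc(OCc2ccccc2)cc(OCc2ccccc2)c1 | intermediate (not isolated)
7 | (R)-1-[3,5-bis(benzyloxy)phenyl]propan-2-ol | C[C@@H](O)Cc1cc(OCc2ccccc2)cc(OCc2ccccc2)c1 | intermediate
8 | methyl (R)-3-hydroxybutanoate | COC(=O)C[C@@H](C)O | starting material
9 | methyl (R)-3-[(tert-butyldimethylsilyl)oxy]butanoate | COC(=O)C[C@@H](C)O[Si](C)(C)C(C)(C)C | intermediate
10 | (R)-3-[(tert-butyldimethylsilyl)oxy]butanoic acid | OC(=O)C[C@@H](C)O[Si](C)(C)C(C)(C)C | intermediate
11 | (R)-1-[3,5-bis(benzyloxy)phenyl]propan-2-yl (R)-3-[(tert-butyldimethylsilyl)oxy]butanoate | C[C@H](Cc1cc(OCc2ccccc2)cc(OCc2ccccc2)c1)OC(=O)C[C@@H](C)O[Si](C)(C)C(C)(C)C | intermediate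
12 | (R)-1-[3,5-bis(benzyloxy)phenyl]propan-2-yl (R)-3-hydroxybutanoate | C[C@H](Cc1cc(OCc2ccccc2)cc(OCc2ccccc2)c1)OC(=O)C[C@@H](C)O | intermediate
13 | 2,4-bis(benzyloxy)-6-bromobenzoyl chloride | O=C(Cl)c1c(Br)cc(OCc2ccccc2)cc1OCc1ccccc1 | intermediate (not isolated)
14 | (R)-4-{[(R)-1-(3,5-bis(benzyloxy)phenyl)propan-2-yl]oxy}-4-oxobutan-2-yl 2,4-bis(benzyloxy)-6-bromobenzoate | C[C@H](Cc1cc(OCc2ccccc2)cc(OCc2ccccc2)c1)OC(=O)C[C@@H](C)OC(=O)c1c(OCc2ccccc2)cc(OCc2ccccc2)cc1Br | intermediate
15 | (R)-pent-4-yn-2-ol | C#CC[C@@H](C)O | starting material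
16 | (R)-4-(benzyloxy)pent-1-yne | C#CC[C@@H](C)OCc1ccccc1 | intermediate
17 | (R)-4-{[(R)-1-(3,5-bis(benzyloxy)phenyl)propan-2-yl]oxy}-4-oxobutan-2-yl 2,4-bis(benzyloxy)-6-[(R)-4-(benzyloxy)pent-1-yn-1-yl]benzoate | C[C@H](Cc1cc(OCc2ccccc2)cc(OCc2ccccc2)c1)OC(=O)C[C@@H](C)OC(=O)c1c(OCc2ccccc2)cc(OCc2ccccc2)cc1C#CC[C@@H](C)OCc1ccccc1 | intermediate
18 | (R)-4-{[(R)-1-(3,5-bis(benzyloxy)phenyl)propan-2-yl]oxy}-4-oxobutan-2-yl 2,4-bis(benzyloxy)-6-[(R)-4-(benzyloxy)-2-oxopentyl]benzoate | C[C@H](Cc1cc(OCc2ccccc2)cc(OCc2ccccc2)c1)OC(=O)C[C@@H](C)OC(=O)c1c(OCc2ccccc2)cc(OCc2ccccc2)cc1CC(=O)C[C@@H](C)OCc1ccccc1 | intermediate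
19 | hansforester K, (R)-4-{[(R)-1-(3,5-dihydroxyphenyl)propan-2-yl]oxy}-4-oxobutan-2-yl 2,4-dihydroxy-6-[(R)-4-hydroxy-2-oxopentyl]benzoate | C[C@H](Cc1cc(O)cc(O)c1)OC(=O)C[C@@H](C)OC(=O)c1c(O)cc(O)cc1CC(=O)C[C@@H](C)O | target

**Step count**
Total: 12 steps. Longest linear sequence: 8 steps (8 → 9 → 10 → 11 → 12 → 14 → 17 → 18 → 19; steps 4, 5, 6, 7, 8, 10, 11, 12).

**Steps most likely to fail**

Step 11 (hydration). The hemi-orthoester formed after water adds may collapse by expelling the unit A–B alcohol instead of opening the ring, which cleaves the aryl ester and gives an isocoumarin. Carbonyl attack at C1' or unassisted hydration would place the ketone at C1', and the Lewis acid could also promote loss of benzyl alcohol from the β-benzyloxy ketone. The fallback avoids the alkyne and sets out from 16 and 14. Mercury-catalysed Markovnikov hydration of the terminal alkyne 16 (HgSO4 cat., dilute H2SO4, aqueous THF) should give (R)-4-(benzyloxy)pentan-2-one F1. Kinetic enolisation on the methyl side with LiN(i-Pr)2 at −78 °C and trapping with Me3SiCl should give (R)-{[4-(benzyloxy)pent-1-en-2-yl]oxy}trimethylsilane F2. Tin-fluoride-promoted, palladium-catalysed arylation of this silyl enol ether with bromide 14 (Bu3SnF, PdCl2[P(o-tolyl)3]2, toluene, 90 °C) should then form the C6–C1' bond with the ketone already at C2', coming back to the route at 18.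

Step 10 (Sonogashira coupling). Oxidative addition into the electron-rich, ortho-substituted aryl bromide may be slow, so that copper-mediated oxidative dimerisation of 16 overtakes the cross-coupling. Prolonged heating in amine may also start elimination of the benzoate from the β-acyloxy ester. The fallback changes the nucleophile and removes both copper and amine; it sets out from 16 and 14. Deprotonation of 16 (n-BuLi, THF, −78 °C) and quenching with Bu3SnCl should give (R)-[4-(benzyloxy)pent-1-yn-1-yl]tributylstannane F3. Stille coupling of F3 with 14 (Pd(PPh3)4, toluene, 100 °C) under neutral conditions should form the same C6–C1' bond and return at 17.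

Step 8 (acylation by the doubly ortho-substituted acid chloride). Acyl transfer to the secondary alcohol may be slow, and extended exposure to amine base may eliminate the newly formed β-aroyloxy ester to a crotonate. The fallback makes the carboxylate the nucleophile and sets out from 4 and 7. Mitsunobu esterification of 4 with purchased tert-butyl (S)-3-hydroxybutanoate F4 (PPh3, DIAD, toluene, 0 °C) should proceed with inversion to tert-butyl (R)-3-{[2,4-bis(benzyloxy)-6-bromobenzoyl]oxy}butanoate F5. Cleavage of the tert-butyl ester (CF3CO2H, CH2Cl2, 0 °C) should give (R)-3-{[2,4-bis(benzyloxy)-6-bromobenzoyl]oxy}butanoic acid F6. Steglich coupling of F6 with alcohol 7 (DCC, DMAP cat., CH2Cl2) returns at 14 and makes steps 4 to 7 unnecessary.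

**Further compounds**
F1 | step 11 | (R)-4-(benzyloxy)pentan-2-one | CC(=O)C[C@@H](C)OCc1ccccc1
F2 | step 11 | (R)-{[4-(benzyloxy)pent-1-en-2-yl]oxy}trimethylsilane | C=C(O[Si](C)(C)C)C[C@@H](C)OCc1ccccc1
F3 | step 10 | (R)-[4-(benzyloxy)pent-1-yn-1-yl]tributylstannane | CCCC[Sn](CCCC)(CCCC)C#CC[C@@H](C)OCc1ccccc1
F4 | step 8 | tert-butyl (S)-3-hydroxybutanoate (purchased) | CC(C)(C)OC(=O)C[C@H](C)O
F5 | step 8 | tert-butyl (R)-3-{[2,4-bis(benzyloxy)-6-bromobenzoyl]oxy}butanoate | CC(C)(C)OC(=O)C[C@@H](C)OC(=O)c1c(Br)cc(OCc2ccccc2)cc1OCc1ccccc1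
F6 | step 8 | (R)-3-{[2,4-bis(benzyloxy)-6-bromobenzoyl]oxy}butanoic acid | OC(=O)C[C@@H](C)OC(=O)c1c(Br)cc(OCc2ccccc2)cc1OCc1ccccc1
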